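**Retrosynthetic overview**

1. Feature: in the γ-lactone (O1, C2 carbonyl, C3 with the exocyclic methylidene, C4 with CO2H, C5 with the C13 chain), C5 is an aldehyde-level carbon held between O1 and C4, and the C4 carboxyl carbon can be carried at the enol ether/formyl level. The trans C4–C5 bond is therefore an oxocarbenium–enolate aldol bond that can be stored in one seven-membered cyclic vinyl acetal.
2. Late disconnections: terminal acetate (enzymatic O-acetylation, last), exocyclic C3=CH2 (α-carboxylation, then decarboxylative Mannich methylenation), lactone C2=O (oxidation of the ring CH2 next to O1) and C4 CO2H (oxidation of CHO), back to a 2,3-trans tetrahydrofuran-3-carbaldehyde.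
3. Key disconnection: C4–C5, by Lewis acid ring contraction of an (S)-2-alkyl-4,5-dihydro-1,3-dioxepine; this closes the only ring (the tetrahydrofuran, later the lactone) and sets both stereocentres.
4. The vinyl acetal comes from enantioselective nickel hydride isomerisation of the achiral 4,7-dihydro-1,3-dioxepine made from 14-acetoxytetradecanal and cis-but-2-ene-1,4-diol; the aldehyde comes from tetradecane-1,14-diol.
5. The acetate protects the chain terminus through the oxidations, is expected to be lost to the methoxide-type magnesium reagent of the methylenation, and is put back in the final step.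

Key step: step 5

Remark on the chemistry (assumption): the sense of induction of the Me-DuPHOS nickel hydride with an unbranched 2-alkyl group and the retentive collapse of the ion pair in the ring contraction are taken as written; if the enantiomeric series results, the (R,R) ligand is used in step 4 and nothing else changes.

**Route**

Step 1
Reactants: 1 tetradecane-1,14-diol
Product: 2 14-hydroxytetradecyl acetate
Conditions: Ac2O (0.9 equiv), pyridine, THF, 0 °C → rt; chromatography, recovered diol recycled
Reagents that add atoms: acetic anhydride CC(=O)OC(C)=O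
Why: Statistical mono-O-acylation (nucleophilic acyl substitution) of a symmetrical diol whose hydroxyls do not influence each other, so a slight deficit of anhydride should give mainly the mono-acetate, which is easily separated from diol and diacetate.

Step 2
Reactants: 2 14-hydroxytetradecyl acetate
Product: 3 14-oxotetradecyl acetate (14-acetoxytetradecanal)
Conditions: TEMPO (10 mol%), PhI(OAc)2 (1.1 equiv), CH2Cl2, rt
Reagents that add atoms: none
Why: Oxoammonium-mediated (TEMPO/PhI(OAc)2) oxidation of a primary alcohol stops at the aldehyde and leaves the acetate untouched.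

Step 3
Reactants: 3 14-oxotetradecyl acetate; 4 (Z)-but-2-ene-1,4-diol
Product: 5 13-(4,7-dihydro-1,3-dioxepin-2-yl)tridecyl acetate
Conditions: 4 (1.5 equiv), p-TsOH·H2O (1 mol%), benzene, reflux (Dean–Stark); Et3N quench
Reagents that add atoms: none
Why: Acid-catalysed acetalisation with azeotropic removal of water, in which the cis geometry of the diol allows closure of the seven-membered ring; the product is achiral because a mirror plane runs through the acetal carbon and the midpoint of the C5=C6 bond.

Step 4
Reactants: 5 13-(4,7-dihydro-1,3-dioxepin-2-yl)tridecyl acetate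
Product: 6 13-[(2S)-4,5-dihydro-1,3-dioxepin-2-yl]tridecyl acetate
Conditions: NiI2[(S,S)-Me-DuPHOS] (2 mol%; Me-DuPHOS = 1,2-bis(2,5-dimethylphospholan-1-yl)benzene), LiBHEt3 (2 mol%), THF, −55 °C; filtration through basic Al2O3
Reagents that add atoms: none
Why: Enantioselective double-bond isomerisation by a chiral nickel hydride (hydrometalation/β-hydride elimination), a known reaction of 2-substituted 4,7-dihydro-1,3-dioxepines, in which the catalyst chooses one of the two enantiotopic directions of migration and so turns the prochiral acetal carbon into the (S) stereocentre, while conjugation with oxygen makes the enol ether the sink and the low temperature suppresses the reverse reaction that would racemise it.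

Step 5
Reactants: 6 13-[(2S)-4,5-dihydro-1,3-dioxepin-2-yl]tridecyl acetate
Product: 9 13-[(2R,3S)-3-formyltetrahydrofuran-2-yl]tridecyl acetate, via oxocarbenium boron-enolate ion pair 7 (not isolated), via cis aldehyde 8 (not isolated)
Conditions: BF3·OEt2 (0.1 equiv), CH2Cl2, −78 °C; Et3N (0.3 equiv), −78 °C → rt; then DBU (0.1 equiv), CH2Cl2, rt
Reagents that add atoms: none
Why: BF3 coordinates the enol ether oxygen O1 of 6 and the C2–O1 bond ionises to ion pair 7, an oxocarbenium ion (O3=C2) tethered through C4–C5 to a boron enolate (C6=C7–O); C6 then attacks C2, which forms the C2–C3 bond of the tetrahydrofuran (the later lactone C5–C4 bond) and contracts the ring from seven to five members, with C7 emerging as the formyl carbon. This is the known Lewis acid ring contraction of 4,5-dihydro-1,3-dioxepines to tetrahydrofuran-3-carbaldehydes, a 1,3 O-to-C vinyl acetal rearrangement of the Petasis–Ferrier family that amounts to an intramolecular Mukaiyama-type aldol addition. The ring closes in the 5-(enolexo)-endo-trig mode, which is acceptable here because the electrophile is a cation held against the enolate in a contact ion pair. C2 of the tetrahydrofuran is controlled by the acetal configuration: at −78 °C in CH2Cl2 the enolate carbon should bond on the face the vinyl oxygen has just left (retention) before the tethered cation can turn over; C3 is first set under kinetic control by the Z enolate (cis aldehyde 8 expected to predominate) and is then equilibrated by DBU through the enol to the more stable 2,3-trans aldehyde 9, which cannot disturb C2 because retro-oxa-Michael opening would be the reverse of a 5-endo-trig closure. The step needs ionisation of the vinyl acetal in the presence of the primary acetate, which the much greater Lewis basicity and ionisability of the acetal secure with a catalytic Lewis acid, and it needs the product not to re-ionise, which the cold amine quench secures before the base treatment.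

Step 6
Reactants: 9 13-[(2R,3S)-3-formyltetrahydrofuran-2-yl]tridecyl acetate
Product: 10 (2R,3S)-2-(13-acetoxytridecyl)tetrahydrofuran-3-carboxylic acid
Conditions: NaClO2 (2 equiv), NaH2PO4, 2-methylbut-2-ene, t-BuOH/H2O, 0 °C → rt
Reagents that add atoms: sodium chlorite [Na+].[O-]Cl=O
Why: Pinnick oxidation converts the aldehyde to the acid under buffered, weakly acidic conditions that do not enolise it, so C3 keeps its configuration, and the alkene scavenger removes hypochlorous acid.

Step 7
Reactants: 10 (2R,3S)-2-(13-acetoxytridecyl)tetrahydrofuran-3-carboxylic acid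
Product: 11 (2R,3S)-2-(13-acetoxytridecyl)-5-oxotetrahydrofuran-3-carboxylic acid
Conditions: RuCl3·xH2O (5 mol%), NaIO4 (4 equiv), EtOAc/MeCN/H2O (2:2:3), rt
Reagents that add atoms: sodium periodate [Na+].[O-]I(=O)(=O)=O
Why: RuO4 oxidation of an ether α-CH2 to an ester carbonyl (RuO4 regenerated by periodate) should attack the unhindered ring CH2 next to oxygen in preference to the chain-bearing methine, which is more hindered and inductively deactivated by the neighbouring carboxyl, and so give the γ-lactone with both stereocentres untouched.

Step 8
Reactants: 11 (2R,3S)-2-(13-acetoxytridecyl)-5-oxotetrahydrofuran-3-carboxylic acid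
Product: 14 (2R,3S)-2-(13-hydroxytridecyl)-4-methylidene-5-oxotetrahydrofuran-3-carboxylic acid, via lactone diacid 12 (not isolated), via Mannich adduct 13 (not isolated)
Conditions: MeOMgOCO2Me (2 M in DMF, 30 equiv), 130 °C; ice-cold 6 M HCl, EtOAc extraction; crude diacid: 37% aq. HCHO, PhNHMe, NaOAc, AcOH, rt
Reagents that add atoms: formaldehyde C=O
Why: Stiles carboxylation followed by decarboxylative Mannich methylenation, the standard α-methylenation of paraconic acids with a free C4 carboxyl, in which the lactone α-carbon is carboxylated as a chelated magnesium enolate-carboxylate, the iminium ion from HCHO/PhNHMe adds to the malonic carbon and CO2 and amine are then lost to leave the exocyclic alkene; the primary acetate is expected to be methanolysed by the large excess of magnesium methoxide species at 130 °C (any that survives is already 15 and converges in step 9), and the two stereocentres are not touched, trans being the stable arrangement.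

Step 9
Reactants: 14 (2R,3S)-2-(13-hydroxytridecyl)-4-methylidene-5-oxotetrahydrofuran-3-carboxylic acid
Product: 15 (2R,3S)-2-(13-acetoxytridecyl)-4-methylidene-5-oxotetrahydrofuran-3-carboxylic acid (target)
Conditions: Novozym 435 (immobilised Candida antarctica lipase B), vinyl acetate (10 equiv), MTBE, 30 °C
Reagents that add atoms: vinyl acetate C=COC(C)=O
Why: Lipase-catalysed irreversible transesterification with an enol ester acetylates the unhindered primary alcohol under neutral conditions, so no mixed anhydride forms at the carboxyl and no base is present to move the exocyclic double bond into the ring.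

**Compound list**

1 | tetradecane-1,14-diol | OCCCCCCCCCCCCCCO | starting material
2 | 14-hydroxytetradecyl acetate | CC(=O)OCCCCCCCCCCCCCCO | intermediate
3 | 14-oxotetradecyl acetate | CC(=O)OCCCCCCCCCCCCCC=O | intermediate
4 | (Z)-but-2-ene-1,4-diol | OC/C=C\CO | starting material
5 | 13-(4,7-dihydro-1,3-dioxepin-2-yl)tridecyl acetate | CC(=O)OCCCCCCCCCCCCCC1OCC=CCO1 | intermediate
6 | 13-[(2S)-4,5-dihydro-1,3-dioxepin-2-yl]tridecyl acetate | C1CO[C@H](CCCCCCCCCCCCCOC(C)=O)OC=C1 | intermediate
7 | oxocarbenium boron-enolate ion pair from ionisation of 6 (not isolated) | CC(=O)OCCCCCCCCCCCCC/C=[O+]/CC/C=C\O[B-](F)(F)F | intermediate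
8 | 13-[(2R,3R)-3-formyltetrahydrofuran-2-yl]tridecyl acetate, cis aldehyde (not isolated) | C1CO[C@H](CCCCCCCCCCCCCOC(C)=O)[C@@H]1C=O | intermediate
9 | 13-[(2R,3S)-3-formyltetrahydrofuran-2-yl]tridecyl acetate | C1CO[C@H](CCCCCCCCCCCCCOC(C)=O)[C@H]1C=O | intermediate
10 | (2R,3S)-2-(13-acetoxytridecyl)tetrahydrofuran-3-carboxylic acid | C1CO[C@H](CCCCCCCCCCCCCOC(C)=O)[C@H]1C(=O)O | intermediate
11 | (2R,3S)-2-(13-acetoxytridecyl)-5-oxotetrahydrofuran-3-carboxylic acid | C1C(=O)O[C@H](CCCCCCCCCCCCCOC(C)=O)[C@H]1C(=O)O | intermediate
12 | (2R,3S)-2-(13-hydroxytridecyl)-5-oxotetrahydrofuran-3,4-dicarboxylic acid, C4 epimers (not isolated) | OC(=O)C1C(=O)O[C@H](CCCCCCCCCCCCCO)[C@H]1C(=O)O | intermediate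
13 | (2R,3S)-2-(13-hydroxytridecyl)-4-[(N-methylanilino)methyl]-5-oxotetrahydrofuran-3,4-dicarboxylic acid, C4 epimers (not isolated) | OC(=O)C1(CN(C)c2ccccc2)C(=O)O[C@H](CCCCCCCCCCCCCO)[C@H]1C(=O)O | intermediate
14 | (2R,3S)-2-(13-hydroxytridecyl)-4-methylidene-5-oxotetrahydrofuran-3-carboxylic acid | C=C1C(=O)O[C@H](CCCCCCCCCCCCCO)[C@H]1C(=O)O | intermediate
15 | (2R,3S)-2-(13-acetoxytridecyl)-4-methylidene-5-oxotetrahydrofuran-3-carboxylic acid | C=C1C(=O)O[C@H](CCCCCCCCCCCCCOC(C)=O)[C@H]1C(=O)O | target

**Step count**

Total steps: 9. Longest linear sequence: 9 steps (1 to 15); diol 4 enters at step 3.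

**Steps most likely to fail**

Step 5 (ring contraction). The oxocarbenium ion of the ion pair may turn over before the C–C bond forms, so that the acetal configuration is only partly transferred and the chain-bearing carbon is partly racemised. Adventitious water would also hydrolyse the vinyl acetal. The fallback moves stereocontrol to an auxiliary; it sets out from aldehyde 3 and returns at lactone acid 11.
- (S)-4-Benzyloxazolidin-2-one is N-acylated with 4-tert-butoxy-4-oxobutanoic acid (PivCl, Et3N; then the lithiated oxazolidinone) to give (S)-4-benzyl-3-(4-tert-butoxy-4-oxobutanoyl)oxazolidin-2-one F1.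
- Its Z boron enolate (Bu2BOTf, i-Pr2NEt, CH2Cl2, −78 °C) adds to 3 in an Evans syn aldol reaction to give (S)-4-benzyl-3-[(2S,3R)-16-acetoxy-2-(2-tert-butoxy-2-oxoethyl)-3-hydroxyhexadecanoyl]oxazolidin-2-one F2.
- TFA in CH2Cl2 removes the tert-butyl ester and closes the γ-lactone to 13-[(2R,3S)-3-{[(4S)-4-benzyl-2-oxooxazolidin-3-yl]carbonyl}-5-oxotetrahydrofuran-2-yl]tridecyl acetate F3. The ring is trans because the syn aldol places the chain and the imide carbonyl anti across the new ring.
- LiOH/H2O2 (THF/H2O, 0 °C, short contact) cleaves the auxiliary and gives 11.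

Step 4 (enantioselective isomerisation). The catalyst may discriminate poorly between the two enantiotopic directions of migration when the 2-substituent is an unbranched alkyl chain, and reversible hydride addition may erode the enantiomeric excess. The fallback replaces catalyst control by resolution. The sequence is carried through steps 5 to 7 with whatever enrichment is obtained. The fallback sets out from lactone acid 11 of insufficient enantiomeric purity. This is crystallised from EtOAc/EtOH with 1-phenylethylamine (whichever enantiomer gives the less soluble salt of the wanted acid) as 1-phenylethylammonium (2R,3S)-2-(13-acetoxytridecyl)-5-oxotetrahydrofuran-3-carboxylate F4. Dilute HCl liberates the acid and the route is rejoined at 11.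

Step 8 (carboxylation and methylenation). Carboxylation of the lactone α-carbon may stay incomplete, the diacid may lose CO2 before the Mannich step, and the new double bond may migrate into the ring under prolonged basic heating. The fallback uses enolate aminomethylation; it sets out from 11 and returns at 14.
- K2CO3 in MeOH followed by acidification (which recloses any opened lactone) removes the acetate and gives (2R,3S)-2-(13-hydroxytridecyl)-5-oxotetrahydrofuran-3-carboxylic acid F5.
- LiN(SiMe3)2 (3.3 equiv, THF, −78 °C) forms the alkoxide, the carboxylate and the lactone enolate. Eschenmoser's salt (CH2=NMe2+ I−, excess) aminomethylates the enolate carbon to give (2R,3S)-4-[(dimethylamino)methyl]-2-(13-hydroxytridecyl)-5-oxotetrahydrofuran-3-carboxylic acid F6 after aqueous work-up.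
- Quaternisation with MeI in MeOH and elimination with aqueous NaHCO3 gives 14.

**Further compounds**

F1 | step 5 | (S)-4-benzyl-3-(4-tert-butoxy-4-oxobutanoyl)oxazolidin-2-one | CC(C)(C)OC(=O)CCC(=O)N1[C@@H](Cc2ccccc2)COC1=O
F2 | step 5 | (S)-4-benzyl-3-[(2S,3R)-16-acetoxy-2-(2-tert-butoxy-2-oxoethyl)-3-hydroxyhexadecanoyl]oxazolidin-2-one | CC(=O)OCCCCCCCCCCCCC[C@@H](O)[C@H](CC(=O)OC(C)(C)C)C(=O)N1[C@@H](Cc2ccccc2)COC1=O
F3 | step 5 | 13-[(2R,3S)-3-{[(4S)-4-benzyl-2-oxooxazolidin-3-yl]carbonyl}-5-oxotetrahydrofuran-2-yl]tridecyl acetate | C1C(=O)O[C@H](CCCCCCCCCCCCCOC(C)=O)[C@H]1C(=O)N2[C@@H](Cc3ccccc3)COC2=O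
F4 | step 4 | 1-phenylethylammonium (2R,3S)-2-(13-acetoxytridecyl)-5-oxotetrahydrofuran-3-carboxylate (cation drawn without its configuration) | C1C(=O)O[C@H](CCCCCCCCCCCCCOC(C)=O)[C@H]1C(=O)[O-].CC([NH3+])c1ccccc1
F5 | step 8 | (2R,3S)-2-(13-hydroxytridecyl)-5-oxotetrahydrofuran-3-carboxylic acid | C1C(=O)O[C@H](CCCCCCCCCCCCCO)[C@H]1C(=O)O
F6 | step 8 | (2R,3S)-4-[(dimethylamino)methyl]-2-(13-hydroxytridecyl)-5-oxotetrahydrofuran-3-carboxylic acid (C4 configuration not defined, removed on elimination) | CN(C)CC1C(=O)O[C@H](CCCCCCCCCCCCCO)[C@H]1C(=O)O
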